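Readings and results come from a simulation with constants of no real substance.

The midnight run had 1.50 times the partner of the autumn run, and the logarithm of starting material charged over starting material left grew 1.51 times. Per equivalent of partner, that logarithm averages 0.232 in these two runs. We call it the reach, the logarithm of charged over left per equivalent of partner at this charge of starting material.

| setting | autumn | midnight | winter | flask |
|---|---|---|---|---|
| starting material | 0.20 M | 0.20 M | 0.30 M | 0.20 M |
| partner | 0.10 M | 0.15 M | 0.20 M | 0.200 M |
| remark | run made earlier | run made earlier | run made earlier |  |
| time |  |  |  | 3.0 min |

- autumn (time / min: single product / %, tris adduct / %, starting material / %): 0.250: 5.8, 0.3, 93.6; 0.667: 9.3, 0, 90.8; 1.50: 9.9, 0, 89.1; 4.00: 9.9, 0, 89.1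
- midnight (time / min: single product / %, tris adduct / %, starting material / %): 0.250: 8.5, 0, 90.5; 0.667: 12.5, 0.1, 85.9; 1.50: 13.0, 0, 83.9; 4.00: 14.1, 0, 84.0
- winter (time / min: single product / %, tris adduct / %, starting material / %): 0.417: 12.9, 0, 85.7; 1.33: 15.3, 0, 81.6; 2.50: 14.8, 0.5, 81.5; 4.00: 16.0, 0.4, 81.5

(scatter of a reading: 0.3 percentage points)



1. equivalents of partner to starting material, everything else as given, that leave most single product at 3.0 min
2. the amount of single product then, in percent of the starting material charged
3. the amount of single product with the amounts as given

Starting material stood still in the autumn run by 1.50 min, earlier than the flask's 3.0 min. The reach therefore says the flask loses a fraction x = 20.7% of its starting material. Single product is made from the starting material lost, so x is our first estimated bound from above. The correction is the gap between x and single product; we assume this gap is a follow-on product of single product, which at small x grows as the square of x. Gap over that square reads 0.842 in the autumn run and 0.730 in the winter run; on that assumption, this ratio is half the selectivity factor of the second step over the first. The winter reading brings our estimated upper bound down to 17.6%. A ratio of 1, within the scatter of the autumn gap, gives the estimated lower bound 16.4%. That lower edge, x minus its square, peaks at x = 0.5, so our own reckoning for the best recipe is 25.0% at 2.99 equiv.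

The forecast, seeing “a fast equilibrium”, gives 18.5% for the flask, above our bracket, and 36% at 4.5 equiv for the best recipe.

The flask gives 16.5%, inside the bracket, with 79.3% of its starting material left, and the best recipe gives 25.3% at 3.06 equiv.

    partner + tris adduct → tetra adduct + released group (k = 0.127 L mol⁻¹ s⁻¹)
    partner → decomposed reagent (k = 0.0392 s⁻¹)
    partner + double product → tris adduct + released group (k = 0.0326 L mol⁻¹ s⁻¹)
    starting material + partner → single product + released group (k = 0.0607 L mol⁻¹ s⁻¹)
    partner + single product → double product + released group (k = 0.119 L mol⁻¹ s⁻¹)

The neighbour flask has 0.50 M of partner, or 2.50 equiv. The reach puts its starting material left at 56.0%, and the lower edge puts its single product at 24.6%. The neighbour flask holds 56% of its starting material and 24.8% single product at 3.00 min.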